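Start with the amounts: count each species as a fraction of the starting material charged, and ask which of two fractions leads when one charge is read at three times, as oak, larch and birch.

| flask | starting material | coupling partner | second substrate | remark | time |
|---|---|---|---|---|---|
| eta | 0.61 M | 0.30 M | 0.122 M | run made earlier |  |
| alpha | 0.61 M | 0.46 M | 0.122 M | run made earlier |  |
| epsilon | 1.2 M | 0.61 M | 0.122 M | run made earlier |  |
| oak | 0.61 M | 0.610 M | 0.122 M |  | 20 min |
| larch | 0.61 M | 0.610 M | 0.122 M |  | 40 min |
| birch | 0.61 M | 0.610 M | 0.122 M |  | 80 min |

| run | time / min | starting material / % | target / % |
|---|---|---|---|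
| eta | 2.50 | 90.5 | 1.4 |
| eta | 5.00 | 80.5 | 5.2 |
| eta | 6.00 | 79.0 | 5.7 |
| eta | 10.0 | 69.8 | 7.4 |
| eta | 12.0 | 68.6 | 6.9 |
| eta | 15.0 | 65.5 | 10.4 |
| alpha | 0.833 | 95.2 | 0.6 |
| alpha | 2.50 | 89.0 | 5.3 |
| alpha | 5.00 | 78.6 | 7.2 |
| alpha | 6.00 | 79.3 | 7.8 |
| alpha | 10.0 | 68.3 | 10.2 |
| alpha | 12.0 | 64.7 | 11.3 |
| alpha | 15.0 | 63.2 | 13.3 |
| epsilon | 1.33 | 91.9 | 5.0 |
| epsilon | 2.50 | 87.0 | 5.8 |
| epsilon | 5.00 | 78.1 | 9.8 |
| epsilon | 8.00 | 71.1 | 10.6 |
| epsilon | 15.0 | 61.8 | 14.6 |

(scatter of a reading: 1 percentage point)

- reactions considered so far: second substrate + coupling partner <-> second product; 2 coupling partner -> self-condensation product; starting material + coupling partner <-> target; starting material <-> dormant form; second substrate -> decomposition product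

1. which of these there is most of at the end, counted by the starting material in it, oak (starting material / target)
2. which of these there is most of at the end, counted by the starting material in it, larch (starting material / target)
3. which of these there is most of at the end, counted by the starting material in it, birch (starting material / target)
4. final amount of the leader among these, as a percentage of the starting material charged, in oak
5. final amount of the leader among these, as a percentage of the starting material charged, in larch
6. final amount of the leader among these, as a percentage of the starting material charged, in birch

1. Put in the coupling and nothing else. Hold the coupling partner at its charge, a pseudo-first-order picture. The alpha run made 7.2% target by 5.00 min on 0.46 M of partner, so scale that to oak's 0.610 M: the rate is 0.0191 min⁻¹. Oak then keeps 68.3% starting material at 20 min, with 31.7% target.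

2. Add the slide to the dormant form. Nobody reads the dormant form, so take it by difference, and follow its share of everything not yet target. The mean of eta and alpha gives 0.152 at 5.00 min and 0.243 at 10.0 min. The second interval therefore adds 0.599 of the first. Read as an exponential climb, that is a half-life of 6.76 min and a ceiling of 0.379.

3. Keep the complement: the free share, the fraction of everything not yet target that stays starting material once several half-lives have passed, 0.621. Starting material is then the free share times what is not target. Oak's 20 min is 2.96 half-lives, so its dormant share stands at 0.330. On the target of step 1, starting material drops to 45.7%.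

4. Add the rest: the second substrate and self-condensation also take coupling partner. The epsilon run has oak's partner charge, and between 8.00 min and 15.0 min its target gains 0.00571 min⁻¹, less than the rate of step 1. Extended to 20 min, that gives 17.5% target, and my oak figure rises to 55.3% starting material. Larch and birch, with more target, fall below 51.3%. With the free share held, the lead changes at target 38.3%, above my oak target.

5. The forecast names starting material in oak, starting material in larch and starting material in birch, at 56%, 50% and 47%: “Starting material therefore stays the leader throughout”. It puts larch target at 22%, whereas my free share needs 19.5% to reach its larch figure, so the two differ there.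

    second substrate + coupling partner ⇌ second product (K = 3.40 M⁻¹, k = 0.490 M⁻¹ min⁻¹)
    2 coupling partner → self-condensation product (k = 0.170 M⁻¹ min⁻¹)
    starting material + coupling partner ⇌ target (K = 71.0 M⁻¹, k = 0.0540 M⁻¹ min⁻¹)
    starting material ⇌ dormant form (K = 0.580, k = 0.0350 min⁻¹)
    second substrate → decomposition product (k = 9.10 × 10⁻⁵ min⁻¹)

6. The leader is starting material in oak at 56.2%, starting material in larch at 50.3%, and starting material in birch at 48.1%, as forecast. In larch at 40.0 min the forward slide runs at 12 times the forward coupling, against 1.1 at the start. The free share on larch's 20.5% target gives 49.4%, and on the 0.37 M neighbour's 21.6% target it gives 48.7% against 49.5%. With the free share held, the lead passes to target at 38.3%, and oak at 200 min holds 25.9%; oak's starting material moves 6 points with the time cut to 13.1 min or the partner cut to 0.217 M.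

(All runs are calculated for an exercise, and the scatter is random.)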